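**Plan**

- Retrosynthesis: cut the three sulfate S–O bonds and the two benzyl C–O bonds, then the C3–O bond and the C2=C3 unsaturation, which leads back to a 5,7-dihydroxyflavanone.
- Enabling feature: ring A has its oxygens on C5, C7 and C8a on alternate carbons (an acetate-type phloroglucinol), and C4a carries the acyl chain C4–C3–C2 that runs into ring B. This is the connectivity of a tetraketide started from a cinnamoyl unit.
- The flavanone is therefore cut at O1–C2 and C4a–C8a, unfolding rings C and A into a 4-hydroxy-2-pyrone with a cinnamoylmethyl group on C6. This pyrone is cut at its CH2–CO bond (pyrone dianion plus cinnamoyl Weinreb amide) and at the alkene (Horner–Wadsworth–Emmons).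
- Forward order: ring B aldehyde, E-cinnamoyl amide, chain joined to the pyrone, ring A then ring C closed in one flask, ring C aromatised, C3 oxygenated, three hydroxyls sulfated, benzyl groups removed.
- Stereochemistry: the target is achiral. The E-alkene comes from the olefination, and the only stereocentre on the way (flavanone C2) is formed racemic and removed on dehydrogenation.

Key step: step 4

Assumption: the sulfate monoesters are drawn as free hydrogen sulfates, as in the target formula; at the bench the sulfated intermediate and the target would be stored as ammonium or potassium salts and the acid form released only by brief cation exchange.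

**Route**

Step 1
Reactants: 1 4-benzyloxy-3-hydroxybenzaldehyde
Product: 2 4-(benzyloxy)-3-(methoxymethoxy)benzaldehyde
Conditions: MOMCl, iPr2NEt, CH2Cl2, 0 °C to rt
Reagents that add atoms: chloromethyl methyl ether (MOMCl), COCCl
Why: Williamson-type O-alkylation (MOM protection) of the only phenol gives an acetal that withstands the hydride, amide and methoxide bases of steps 2 to 4 and can later be removed without touching benzyl.

Step 2
Reactants: 2 4-(benzyloxy)-3-(methoxymethoxy)benzaldehyde; 3 diethyl (N-methoxy-N-methylcarbamoylmethyl)phosphonate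
Product: 4 (E)-3-[4-(benzyloxy)-3-(methoxymethoxy)phenyl]-N-methoxy-N-methylprop-2-enamide
Conditions: NaH, THF, 0 °C to rt
Reagents that add atoms: none
Why: Horner–Wadsworth–Emmons olefination of an aromatic aldehyde with a stabilised phosphonoacetamide anion should give the E-cinnamoyl Weinreb amide, the geometry following from reversible adduct formation and elimination through the less hindered oxaphosphetane.

Step 3
Reactants: 5 4-hydroxy-6-methyl-2H-pyran-2-one (triacetic acid lactone); 4 (E)-3-[4-(benzyloxy)-3-(methoxymethoxy)phenyl]-N-methoxy-N-methylprop-2-enamide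
Product: 7 6-[(E)-4-[4-(benzyloxy)-3-(methoxymethoxy)phenyl]-2-oxobut-3-en-1-yl]-4-hydroxy-2H-pyran-2-one, via dilithiated pyrone 6 (not isolated)
Conditions: 5 (1.5 equiv), LiN(iPr)2 (3.3 equiv, commercial solution), THF, −78 to −20 °C; then 4, −78 to 0 °C; cold 1 M HCl to pH 3
Reagents that add atoms: none
Why: Acylation of the triacetic lactone dianion at its terminal methyl carbanion is the established entry to 6-(2-oxoalkyl)-4-hydroxy-2-pyrones, and the N-methoxy-N-methyl amide holds the adduct as a lithium chelate until the quench so that neither over-addition nor proton transfer from the product consumes the carbanion.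

Step 4
Reactants: 7 6-[(E)-4-[4-(benzyloxy)-3-(methoxymethoxy)phenyl]-2-oxobut-3-en-1-yl]-4-hydroxy-2H-pyran-2-one
Product: 10 racemic 4'-(benzyloxy)-5,7-dihydroxy-3'-(methoxymethoxy)flavanone, via triketo ester 8 (not isolated), via chalcone 9 (not isolated)
Conditions: Mg(OMe)2 (8 equiv), MeOH, reflux; then 0 °C, AcOH to pH 5, NaOAc, 60 °C
Reagents that add atoms: none
Why: Methoxide from Mg(OMe)2 adds to the lactone carbonyl of 7 and opens the pyrone to the magnesium-chelated triketo ester 8, whose C6 methylene carbanion (flanked by the C5 and C7 ketones, the future C4a) attacks the ester carbon (future C8a) and expels methoxide, after which tautomerisation gives the phloroglucinol ring of chalcone 9. The closest known reaction type is the base-induced opening of 6-(2-oxoalkyl)-4-hydroxy-2-pyrones and 3,5,7-triketo esters followed by Claisen cyclisation to acylphloroglucinols, the laboratory counterpart of the chalcone synthase fold. Ring A closes by a 6-exo-trig Claisen (Dieckmann-type) acylation that forms C4a–C8a, and ring C closes in the buffered acidic stage by 6-endo-trig oxa-Michael addition of an ortho phenol to the enone that forms O1–C2; the two ortho hydroxyls are equivalent, so only one flavanone can result. The new C2 stereocentre has no controlling element and is formed racemic, which is immaterial because step 6 removes it. The step needs the Claisen fold to win over the aldol fold (C2 carbanion onto the C7 ketone, leading to a styryl resorcylate) and over hetero-Michael closure of a chain enol; chelation of the 3,5,7-tricarbonyl array to magnesium holds the C6 carbanion next to the ester, and the water-free methoxide medium keeps the ester from being saponified to the carboxylate that favours the aldol path. The MOM and benzyl ethers are inert to methoxide and to the acetate buffer.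

Step 5
Reactants: 10 racemic 4'-(benzyloxy)-5,7-dihydroxy-3'-(methoxymethoxy)flavanone
Product: 11 racemic 4'-(benzyloxy)-5-hydroxy-7,3'-bis(methoxymethoxy)flavanone
Conditions: MOMCl (1.1 equiv), iPr2NEt, CH2Cl2, 0 °C
Reagents that add atoms: chloromethyl methyl ether (MOMCl), COCCl
Why: The C5 hydroxyl is tied up in a hydrogen bond to the C4 carbonyl, so one equivalent of MOMCl with a hindered amine base should etherify the more acidic and accessible C7 phenol selectively (regioselective phenol O-alkylation).

Step 6
Reactants: 11 racemic 4'-(benzyloxy)-5-hydroxy-7,3'-bis(methoxymethoxy)flavanone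
Product: 13 4'-(benzyloxy)-5-hydroxy-7,3'-bis(methoxymethoxy)flavone, via 3-iodoflavanone 12 (not isolated)
Conditions: I2 (1.1 equiv), pyridine, 90 °C
Reagents that add atoms: none
Why: Iodine in hot pyridine dehydrogenates flavanones to flavones by α-iodination at C3 through the enol followed by base-induced loss of HI, the pyridine buffer sparing the acid-labile MOM acetals while the racemic C2 centre disappears.

Step 7
Reactants: 13 4'-(benzyloxy)-5-hydroxy-7,3'-bis(methoxymethoxy)flavone
Product: 14 5,4'-bis(benzyloxy)-7,3'-bis(methoxymethoxy)flavone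
Conditions: BnBr, K2CO3, nBu4NI (cat.), DMF, 60 °C
Reagents that add atoms: benzyl bromide, BrCc1ccccc1
Why: With the 2,3-double bond in place ring C can no longer open by retro-Michael reaction, so a forcing Williamson benzylation etherifies the chelated 5-OH and removes the last acidic, oxidisable phenol before the oxidation step.

Step 8
Reactants: 14 5,4'-bis(benzyloxy)-7,3'-bis(methoxymethoxy)flavone
Product: 16 5,4'-bis(benzyloxy)-3-hydroxy-7,3'-bis(methoxymethoxy)flavone, via flavone 2,3-epoxide 15 (not isolated)
Conditions: DMDO (acetone solution), CH2Cl2, 0 °C; concentrate; then p-TsOH·H2O (cat.), CH2Cl2, rt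
Reagents that add atoms: dimethyldioxirane (DMDO), CC1(C)OO1
Why: Dimethyldioxirane epoxidises the 2,3-double bond of fully O-protected flavones and trace acid opens the epoxide at C2 to an oxocarbenium ion that loses H3 to give the 3-hydroxyflavone (flavone-to-flavonol oxidation), any premature loss of MOM in the acid stage being harmless because step 9 removes both.

Step 9
Reactants: 16 5,4'-bis(benzyloxy)-3-hydroxy-7,3'-bis(methoxymethoxy)flavone
Product: 17 5,4'-bis(benzyloxy)-3,7,3'-trihydroxyflavone
Conditions: 2 M aq. HCl, MeOH/THF, 40 °C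
Reagents that add atoms: none
Why: Acid-catalysed acetal exchange with methanol cleaves both MOM ethers, while aryl benzyl ethers and the flavonol core are expected to survive these mild conditions.

Step 10
Reactants: 17 5,4'-bis(benzyloxy)-3,7,3'-trihydroxyflavone
Product: 18 5,4'-bis(benzyloxy)flavone-3,7,3'-triyl tris(hydrogen sulfate), isolated as its tris(triethylammonium) salt
Conditions: SO3·NMe3 (excess), Et3N, DMF, 60 °C, Ar; Sephadex LH-20
Reagents that add atoms: sulfur trioxide–trimethylamine complex, C[N+](C)(C)S(=O)(=O)[O-]
Why: O-Sulfonation of phenolic and enolic hydroxyls with the sulfur trioxide–trimethylamine complex under basic conditions is the standard route to flavonoid sulfates, and excess reagent should drive the 7-, 3'- and 3-hydroxyls to completion while C5 and C4' stay blocked as benzyl ethers.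

Step 11
Reactants: 18 5,4'-bis(benzyloxy)flavone-3,7,3'-triyl tris(hydrogen sulfate)
Product: 19 quercetin 3,3',7-trissulfate (5,4'-dihydroxyflavone-3,7,3'-triyl tris(hydrogen sulfate))
Conditions: H2 (1 atm), 10% Pd/C, MeOH/H2O, rt; then Dowex 50W (H+ form), 0 °C
Reagents that add atoms: none
Why: Hydrogenolysis of aryl benzyl ethers over palladium on carbon runs under neutral conditions in which aryl sulfate monoester salts and the flavone double bond are stable, so both benzyl groups should be removed without loss of sulfate.

**Compound list**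

1 | 4-benzyloxy-3-hydroxybenzaldehyde | O=Cc1ccc(OCc2ccccc2)c(O)c1 | starting material
2 | 4-(benzyloxy)-3-(methoxymethoxy)benzaldehyde | O=Cc1ccc(OCc2ccccc2)c(OCOC)c1 | intermediate
3 | diethyl (N-methoxy-N-methylcarbamoylmethyl)phosphonate | CCOP(=O)(CC(=O)N(C)OC)OCC | starting material
4 | (E)-3-[4-(benzyloxy)-3-(methoxymethoxy)phenyl]-N-methoxy-N-methylprop-2-enamide | CON(C)C(=O)/C=C/c1ccc(OCc2ccccc2)c(OCOC)c1 | intermediate
5 | 4-hydroxy-6-methyl-2H-pyran-2-one (triacetic acid lactone) | Cc1cc(O)cc(=O)o1 | starting material
6 | dilithiated pyrone: lithium 6-(lithiomethyl)-2-oxo-2H-pyran-4-olate, formed in the flask | [Li+].[Li+].[CH2-]c1cc([O-])cc(=O)o1 | intermediate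
7 | 6-[(E)-4-[4-(benzyloxy)-3-(methoxymethoxy)phenyl]-2-oxobut-3-en-1-yl]-4-hydroxy-2H-pyran-2-one | O=C(Cc1cc(O)cc(=O)o1)/C=C/c1ccc(OCc2ccccc2)c(OCOC)c1 | intermediate
8 | triketo ester: methyl (E)-9-[4-(benzyloxy)-3-(methoxymethoxy)phenyl]-3,5,7-trioxonon-8-enoate, present as its magnesium chelate, formed in the flask | COC(=O)CC(=O)CC(=O)CC(=O)/C=C/c1ccc(OCc2ccccc2)c(OCOC)c1 | intermediate
9 | chalcone: (E)-3-[4-(benzyloxy)-3-(methoxymethoxy)phenyl]-1-(2,4,6-trihydroxyphenyl)prop-2-en-1-one, formed in the flask | O=C(/C=C/c1ccc(OCc2ccccc2)c(OCOC)c1)c1c(O)cc(O)cc1O | intermediate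
10 | racemic 4'-(benzyloxy)-5,7-dihydroxy-3'-(methoxymethoxy)flavanone | O=C1CC(c2ccc(OCc3ccccc3)c(OCOC)c2)Oc2cc(O)cc(O)c21 | intermediate
11 | racemic 4'-(benzyloxy)-5-hydroxy-7,3'-bis(methoxymethoxy)flavanone | O=C1CC(c2ccc(OCc3ccccc3)c(OCOC)c2)Oc2cc(OCOC)cc(O)c21 | intermediate
12 | 3-iodoflavanone: 3-iodo derivative of 11, racemic, relative configuration at C2/C3 not defined, formed in the flask | O=C1C(I)C(c2ccc(OCc3ccccc3)c(OCOC)c2)Oc2cc(OCOC)cc(O)c21 | intermediate
13 | 4'-(benzyloxy)-5-hydroxy-7,3'-bis(methoxymethoxy)flavone | O=c1cc(-c2ccc(OCc3ccccc3)c(OCOC)c2)oc2cc(OCOC)cc(O)c12 | intermediate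
14 | 5,4'-bis(benzyloxy)-7,3'-bis(methoxymethoxy)flavone | O=c1cc(-c2ccc(OCc3ccccc3)c(OCOC)c2)oc2cc(OCOC)cc(OCc3ccccc3)c12 | intermediate
15 | flavone 2,3-epoxide of 14, racemic, cis-fused oxirane across C2–C3, formed in the flask | O=C1C2OC2(c3ccc(OCc4ccccc4)c(OCOC)c3)Oc3cc(OCOC)cc(OCc4ccccc4)c31 | intermediate
16 | 5,4'-bis(benzyloxy)-3-hydroxy-7,3'-bis(methoxymethoxy)flavone | O=c1c(O)c(-c2ccc(OCc3ccccc3)c(OCOC)c2)oc2cc(OCOC)cc(OCc3ccccc3)c12 | intermediate
17 | 5,4'-bis(benzyloxy)-3,7,3'-trihydroxyflavone | O=c1c(O)c(-c2ccc(OCc3ccccc3)c(O)c2)oc2cc(O)cc(OCc3ccccc3)c12 | intermediate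
18 | 5,4'-bis(benzyloxy)flavone-3,7,3'-triyl tris(hydrogen sulfate), handled as its tris(triethylammonium) salt | O=c1c(OS(=O)(=O)O)c(-c2ccc(OCc3ccccc3)c(OS(=O)(=O)O)c2)oc2cc(OS(=O)(=O)O)cc(OCc3ccccc3)c12 | intermediate
19 | quercetin 3,3',7-trissulfate (achiral) | O=c1c(OS(=O)(=O)O)c(-c2ccc(O)c(OS(=O)(=O)O)c2)oc2cc(OS(=O)(=O)O)cc(O)c12 | target

**Step count and risks**

Total step count: 11. Longest linear sequence: 11 steps (compound 1 to compound 19 through steps 1 to 11); compounds 3 and 5 are commercial and enter in steps 2 and 3.

Steps most likely to fail: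

Step 4. After ring opening the chain may fold by the aldol mode instead of the Claisen mode, or the stabilised pyronate may resist methoxide, so that ring A is not formed cleanly. The fallback builds ring A from a preformed arene; it sets out from compound 2 and comes back at compound 11. Commercial 2',4',6'-trihydroxyacetophenone is protected at its non-chelated para hydroxyl (MOMCl, iPr2NEt, CH2Cl2) to give 1-[2,6-dihydroxy-4-(methoxymethoxy)phenyl]ethanone F1. Claisen–Schmidt condensation of F1 with aldehyde 2 (KOH, EtOH/H2O, rt) should give (E)-3-[4-(benzyloxy)-3-(methoxymethoxy)phenyl]-1-[2,6-dihydroxy-4-(methoxymethoxy)phenyl]prop-2-en-1-one F2. NaOAc in hot EtOH isomerises F2 to flavanone 11, and the route continues with step 6.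

Step 3. The dianion may add in conjugate fashion to the cinnamoyl amide, or the poorly soluble dilithio salt may react incompletely. The fallback forms the alkene by aldol condensation after a simple acetylation; it sets out from compound 5 and comes back at compound 7. The dianion of 5 (LiN(iPr)2, THF) is acylated with N-methoxy-N-methylacetamide to 4-hydroxy-6-(2-oxopropyl)-2H-pyran-2-one F3. The trianion of F3 (LiN(iPr)2, 3.3 equiv, −78 °C) should add through its terminal methyl carbanion to aldehyde 2 to give racemic 6-[4-[4-(benzyloxy)-3-(methoxymethoxy)phenyl]-4-hydroxy-2-oxobutyl]-4-hydroxy-2H-pyran-2-one F4. Dehydration of F4 with catalytic pyridinium p-toluenesulfonate in warm toluene gives the E-enone 7.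

Step 8. Epoxidation of the electron-poor 2,3-double bond may be sluggish, with competing oxidation of benzylic and acetal C–H bonds by the dioxirane. The fallback replaces the electrophilic oxidation by deprotonation, borylation and oxidation; it sets out from compound 14 and comes back at compound 16. LiN(iPr)2 in THF at −78 °C lithiates C3 next to the C4 carbonyl, and B(OMe)3 traps the anion as 5,4'-bis(benzyloxy)-3-(dimethoxyboryl)-7,3'-bis(methoxymethoxy)flavone F5. Oxidation of F5 in the same flask with H2O2/AcOH should give flavonol 16.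

**Further compounds**

F1 | step 4 | 1-[2,6-dihydroxy-4-(methoxymethoxy)phenyl]ethanone | CC(=O)c1c(O)cc(OCOC)cc1O
F2 | step 4 | (E)-3-[4-(benzyloxy)-3-(methoxymethoxy)phenyl]-1-[2,6-dihydroxy-4-(methoxymethoxy)phenyl]prop-2-en-1-one | O=C(/C=C/c1ccc(OCc2ccccc2)c(OCOC)c1)c1c(O)cc(OCOC)cc1O
F3 | step 3 | 4-hydroxy-6-(2-oxopropyl)-2H-pyran-2-one | CC(=O)Cc1cc(O)cc(=O)o1
F4 | step 3 | racemic 6-[4-[4-(benzyloxy)-3-(methoxymethoxy)phenyl]-4-hydroxy-2-oxobutyl]-4-hydroxy-2H-pyran-2-one | O=C(Cc1cc(O)cc(=O)o1)CC(O)c1ccc(OCc2ccccc2)c(OCOC)c1
F5 | step 8 | 5,4'-bis(benzyloxy)-3-(dimethoxyboryl)-7,3'-bis(methoxymethoxy)flavone | COB(OC)c1c(-c2ccc(OCc3ccccc3)c(OCOC)c2)oc2cc(OCOC)cc(OCc3ccccc3)c2c1=O
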